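The C50 polyene is disconnected at the C14'–C15' single bond (carotenoid numbering), where the methyl-branched C13'=C14' alkene meets the central C15=C15' alkene. The cyclohexene half enters as a terminal trienyne that still lacks methyl C20'. In one flask, zirconium-catalysed syn-methylalumination adds C20', fixes the E geometry of C13'=C14' and gives an alkenylalane. Pd/Zn-catalysed cross-coupling then joins it to the acyclic heptaenyl bromide with retention on both sides. The step exploits the C13'(CH3)=C14'H–C15'H= motif. Both termini come from one chiral N-acyl oxazolidinone: the C1 tertiary radical is hydrated in the acyclic half and closes the C1'–C6' bond of the cyclohexene ring in the other.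

Key step: step 25

Remark on the chemistry: carotenoid numbering is used throughout. Unprimed locants belong to the acyclic half, primed locants to the ring half, and C1''–C4'' to the chain on C2'. The sulfone-bearing carbon of 20 and 42 is assumed to be an epimer mixture; this is inconsequential because the centre is destroyed in the same flask.

Step 1
Reactants: 1 acetylene
Product: 2 (E)-1-bromo-2-iodoethene
Conditions: IBr, 48% aq HBr, 0 °C, acetylene bubbled through
Reagents that add atoms: iodine monobromide, BrI
Why: Electrophilic anti addition of I–Br to the alkyne through a bridged iodonium ion should give the E dihalide, which is too electron-poor to add a second equivalent.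

Step 2
Reactants: 2 (E)-1-bromo-2-iodoethene; 3 ethynyltrimethylsilane
Product: 4 (E)-(4-bromobut-3-en-1-ynyl)trimethylsilane
Conditions: PdCl2(PPh3)2 (2 mol %), CuI (4 mol %), i-Pr2NH, THF, 0 °C
Reagents that add atoms: none
Why: Sonogashira coupling in which zerovalent palladium inserts only into the weaker C–I bond, with retention of the E geometry, so the C–Br bond is kept for later use.

Step 3
Reactants: 5 prop-2-yn-1-ol; 4 (E)-(4-bromobut-3-en-1-ynyl)trimethylsilane
Product: 7 (2E,4E)-2-methyl-7-(trimethylsilyl)hepta-2,4-dien-6-yn-1-ol, via alkenylalane 6 (not isolated)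
Conditions: Me3Al (3 equiv), Cp2ZrCl2 (0.25 equiv), (CH2Cl)2, 0 to 23 °C; volatiles removed in vacuo; then 4, ZnCl2 (1 equiv), Pd2(dba)3 (2.5 mol %), P(2-furyl)3 (10 mol %), DMF, 23 °C; aq NH4Cl
Reagents that add atoms: trimethylaluminium, C[Al](C)C
Why: Zirconium-catalysed syn-carboalumination of the aluminium propargyl alkoxide places methyl on the internal carbon, and Negishi coupling of the alkenyl metal with 4 proceeds with retention, so both alkenes should be E.

Step 4
Reactants: 7 (2E,4E)-2-methyl-7-(trimethylsilyl)hepta-2,4-dien-6-yn-1-ol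
Product: 8 [(3E,5E)-7-bromo-6-methylhepta-3,5-dien-1-ynyl]trimethylsilane
Conditions: CBr4, PPh3, CH2Cl2, 0 °C, dark
Reagents that add atoms: carbon tetrabromide, BrC(Br)(Br)Br
Why: Appel bromination displaces the oxyphosphonium ion of the primary allylic alcohol by SN2 under neutral conditions that leave the dienyne and the C–Si bond untouched.

Step 5
Reactants: 9 (R)-4-benzyloxazolidin-2-one; 10 3-methylbut-2-enoyl chloride
Product: 11 (R)-4-benzyl-3-(3-methylbut-2-enoyl)oxazolidin-2-one
Conditions: n-BuLi, THF, −78 °C; then 10, −78 to 0 °C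
Reagents that add atoms: none
Why: N-Acylation of the lithiated oxazolidinone by the acid chloride is the standard entry to Evans imides and does not touch the stereocentre of the auxiliary.

Step 6
Reactants: 11 (R)-4-benzyl-3-(3-methylbut-2-enoyl)oxazolidin-2-one; 12 1-bromo-3-methylbut-2-ene
Product: 13 (R)-4-benzyl-3-[(R)-5-methyl-2-(prop-1-en-2-yl)hex-4-enoyl]oxazolidin-2-one
Conditions: NaHMDS (1.1 equiv), THF, −78 °C; then 12; AcOH quench at −78 °C
Reagents that add atoms: none
Why: Evans asymmetric alkylation of the chelated sodium dienolate occurs at the alpha carbon (deconjugative alkylation) on the face opposite the benzyl group, which sets C2 (R at this stage) and creates the isopropenyl group.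

Step 7
Reactants: 13 (R)-4-benzyl-3-[(R)-5-methyl-2-(prop-1-en-2-yl)hex-4-enoyl]oxazolidin-2-one
Product: 14 (R)-lavandulol
Conditions: LiBH4, MeOH (1 equiv), Et2O, 0 °C
Reagents that add atoms: none
Why: Reductive cleavage of the imide by LiBH4 is faster than enolisation, so the labile alpha stereocentre is kept and the auxiliary is released.

Step 8
Reactants: 14 (R)-lavandulol
Product: 15 (R)-3-(iodomethyl)-2,6-dimethylhepta-1,5-diene
Conditions: I2, PPh3, imidazole, CH2Cl2, 0 °C
Reagents that add atoms: iodine, II
Why: Appel-type iodination displaces the primary hydroxyl group by SN2 at a carbon that is not stereogenic.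

Step 9
Reactants: 15 (R)-3-(iodomethyl)-2,6-dimethylhepta-1,5-diene; 16 sodium benzenesulfinate
Product: 17 (R)-lavandulyl phenyl sulfone
Conditions: DMF, 50 °C
Reagents that add atoms: none
Why: SN2 S-alkylation of the soft sulfinate anion by the primary iodide in a dipolar aprotic solvent should give the sulfone rather than the sulfinate ester.

Step 10
Reactants: 17 (R)-lavandulyl phenyl sulfone
Product: 18 (R)-2,6-dimethyl-3-[(phenylsulfonyl)methyl]hept-5-en-2-ol
Conditions: Co(acac)2 (20 mol %), PhSiH3 (3 equiv), O2 (1 atm), THF, 23 °C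
Reagents that add atoms: dioxygen, O=O
Why: Mukaiyama hydration, in which hydrogen atom transfer from the cobalt hydride goes to the less hindered 1,1-disubstituted alkene rather than to the trisubstituted prenyl alkene, and O2 traps the tertiary C1 radical faster than the disfavoured four-exo or five-endo closures.

Step 11
Reactants: 18 (R)-2,6-dimethyl-3-[(phenylsulfonyl)methyl]hept-5-en-2-ol
Product: 19 triethylsilyl ether of 18
Conditions: TESOTf, 2,6-lutidine, CH2Cl2, −78 to 0 °C
Reagents that add atoms: triethylsilyl trifluoromethanesulfonate, CC[Si](CC)(CC)OS(=O)(=O)C(F)(F)F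
Why: Silylation of the hindered tertiary alcohol needs the silyl triflate, and the resulting ether withstands the organolithium, alkoxide and organoaluminium reagents that follow.

Step 12
Reactants: 19 triethylsilyl ether of 18; 8 [(3E,5E)-7-bromo-6-methylhepta-3,5-dien-1-ynyl]trimethylsilane
Product: 21 acyclic trienyne (C1–C10), via alkylated sulfone 20 (not isolated)
Conditions: n-BuLi (1.05 equiv), THF, −78 °C; 8, −78 to 0 °C; then t-BuOK (4 equiv), −20 to 0 °C, dark; water
Reagents that add atoms: none
Why: Julia-type sulfone alkylation by the allylic bromide, followed by base-induced 1,2-elimination of benzenesulfinate through the acidic allylic C4–H, should give the conjugated E C3=C4 alkene as the less strained isomer, while tert-butoxide also cleaves the alkynyl C–Si bond.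

Step 13
Reactants: 21 acyclic trienyne (C1–C10); 4 (E)-(4-bromobut-3-en-1-ynyl)trimethylsilane
Product: 24 acyclic pentaenyne (C1–C14), via alkenylalane 22 (not isolated), via silylated pentaenyne 23 (not isolated)
Conditions: Me3Al (2 equiv), Cp2ZrCl2 (0.25 equiv), (CH2Cl)2, 23 °C; volatiles removed in vacuo; 4, ZnCl2 (1 equiv), Pd2(dba)3 (2.5 mol %), P(2-furyl)3 (10 mol %), DMF, 23 °C, dark; work-up; K2CO3, MeOH, 23 °C
Reagents that add atoms: trimethylaluminium, C[Al](C)C
Why: Zirconium-catalysed syn-methylalumination and Negishi coupling add the C9 methyl group and C11–C14 with E geometry through syn addition and retention, and methanolysis then frees the terminal alkyne.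

Step 14
Reactants: 24 acyclic pentaenyne (C1–C14); 2 (E)-1-bromo-2-iodoethene
Product: 26 acyclic heptaenyl bromide (C1–C15'), via alkenylalane 25 (not isolated)
Conditions: Me3Al (2 equiv), Cp2ZrCl2 (0.25 equiv), (CH2Cl)2, 23 °C; volatiles removed in vacuo; 2 (1.5 equiv), ZnCl2 (1 equiv), Pd2(dba)3 (2.5 mol %), P(2-furyl)3 (10 mol %), DMF, 0 to 23 °C, dark; used at once
Reagents that add atoms: trimethylaluminium, C[Al](C)C
Why: The same carboalumination and Negishi coupling sequence, in which zerovalent palladium inserts selectively into the C–I bond of 2, should cap the chain with an E bromovinyl group.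

Step 15
Reactants: 27 2-methyl-2-vinyloxirane
Product: 28 (E)-4-chloro-2-methylbut-2-en-1-ol
Conditions: TiCl4, CH2Cl2, −85 °C; 1 M aq HCl
Reagents that add atoms: titanium tetrachloride, Cl[Ti](Cl)(Cl)Cl
Why: Lewis acid opening of the vinyl epoxide with SN2' delivery of chloride to the vinyl terminus should give the favoured E trisubstituted allylic alcohol.

Step 16
Reactants: 28 (E)-4-chloro-2-methylbut-2-en-1-ol
Product: 29 tert-butyl{[(E)-4-chloro-2-methylbut-2-enyl]oxy}dimethylsilane
Conditions: TBSCl, imidazole, CH2Cl2, 0 °C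
Reagents that add atoms: tert-butyldimethylsilyl chloride, CC(C)(C)[Si](C)(C)Cl
Why: Imidazole-promoted silylation of the primary alcohol is fast, and the allylic chloride is inert under these conditions.

Step 17
Reactants: 11 (R)-4-benzyl-3-(3-methylbut-2-enoyl)oxazolidin-2-one; 29 tert-butyl{[(E)-4-chloro-2-methylbut-2-enyl]oxy}dimethylsilane
Product: 31 alkylated imide of the ring half, via allylic iodide 30 (not isolated)
Conditions: 29, NaI, acetone, 23 °C, dark; concentrated and taken up in THF; added to 11 and NaHMDS (1.1 equiv), THF, −78 to −40 °C; AcOH quench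
Reagents that add atoms: sodium iodide, [Na+].[I-] (its iodine stays only in 30)
Why: Finkelstein exchange makes the electrophile reactive enough at low temperature, and Evans asymmetric deconjugative alkylation on the face opposite the benzyl group sets C2' (R) exactly as in step 6.

Step 18
Reactants: 31 alkylated imide of the ring half
Product: 32 (2R,4E)-6-[(tert-butyldimethylsilyl)oxy]-5-methyl-2-(prop-1-en-2-yl)hex-4-en-1-ol
Conditions: LiBH4, MeOH (1 equiv), Et2O, 0 °C
Reagents that add atoms: none
Why: Reductive cleavage of the imide by LiBH4 preserves the alpha stereocentre and the silyl ether and releases the auxiliary.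

Step 19
Reactants: 32 (2R,4E)-6-[(tert-butyldimethylsilyl)oxy]-5-methyl-2-(prop-1-en-2-yl)hex-4-en-1-ol
Product: 33 primary iodide of the ring half
Conditions: I2, PPh3, imidazole, CH2Cl2, 0 °C
Reagents that add atoms: iodine, II
Why: Appel-type iodination of the only free hydroxyl group proceeds by SN2 at a non-stereogenic carbon under buffered conditions that spare the silyl ether.

Step 20
Reactants: 5 prop-2-yn-1-ol
Product: 35 (Z)-3-iodo-2-methylprop-2-en-1-ol, via magnesacycle 34 (not isolated)
Conditions: MeMgBr (3 equiv), CuI (10 mol %), THF, −10 to 23 °C; then I2, −78 to 0 °C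
Reagents that add atoms: methylmagnesium bromide, C[Mg]Br; iodine, II
Why: Copper-catalysed carbomagnesiation of the magnesium propargyl alkoxide is an alkoxide-directed anti addition that gives a five-membered magnesacycle, so iodinolysis with retention places iodine cis to the CH2OH group.

Step 21
Reactants: 35 (Z)-3-iodo-2-methylprop-2-en-1-ol; 36 diethyl [(phenylsulfonyl)methyl]phosphonate
Product: 38 {[(1E,3Z)-4-iodo-3-methylbuta-1,3-dienyl]sulfonyl}benzene, via iodoenal 37 (not isolated)
Conditions: MnO2, CH2Cl2, 23 °C, dark; filtered; filtrate added to 36 and NaH, THF, 0 °C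
Reagents that add atoms: none
Why: Allylic oxidation by MnO2 and immediate Horner–Wadsworth–Emmons olefination with the sulfonyl-stabilised phosphonate should give the E vinyl sulfone before the labile Z iodoenal can isomerise.

Step 22
Reactants: 33 primary iodide of the ring half; 38 {[(1E,3Z)-4-iodo-3-methylbuta-1,3-dienyl]sulfonyl}benzene
Product: 40 acyclic dienyl sulfone (1E,3Z,6R,8E), via alkylzinc iodide 39 (not isolated)
Conditions: activated Zn dust, LiCl, THF, 40 °C; then 38, PdCl2(dppf) (3 mol %), THF, 23 °C, dark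
Reagents that add atoms: zinc, [Zn] (stays only in 39)
Why: Negishi sp3–sp2 coupling, in which zinc insertion into the primary C–I bond tolerates the silyl ether and the alkenes, and the wide-bite-angle dppf catalyst couples the alkylzinc with the vinyl iodide with retention and without beta-hydride elimination.

Step 23
Reactants: 40 acyclic dienyl sulfone (1E,3Z,6R,8E)
Product: 41 cis-(2'R,6'R)-cyclohexenylmethyl phenyl sulfone
Conditions: Fe(acac)3 (30 mol %), PhSiH3 (2.5 equiv), EtOH, 60 °C, 0.02 M, argon
Reagents that add atoms: none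
Why: Metal-hydride hydrogen atom transfer Giese cyclisation, in which the iron hydride delivers H to the isopropenyl CH2 and the nucleophilic tertiary C1' radical adds six-exo to C6' (the beta carbon of the vinyl sulfone, held close by the Z C4'=C5' alkene) through a chair-like transition state with the C2' chain and the sulfonylmethyl arm both pseudo-equatorial, which should set C6' (R) cis to C2'.

Step 24
Reactants: 41 cis-(2'R,6'R)-cyclohexenylmethyl phenyl sulfone; 8 [(3E,5E)-7-bromo-6-methylhepta-3,5-dien-1-ynyl]trimethylsilane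
Product: 43 ring-half trienyne (C1'–C14'), via alkylated sulfone 42 (not isolated)
Conditions: n-BuLi (1.05 equiv), THF, −78 °C; 8, −78 to 0 °C; then t-BuOK (4 equiv), −20 to 0 °C, dark; water
Reagents that add atoms: none
Why: Julia-type sulfone alkylation, then base-induced elimination of benzenesulfinate through the more acidic C8'–H (allylic to the dienyne) rather than the hindered C6'–H, should give the E C7'=C8' alkene, and tert-butoxide also removes the alkynyl silyl group.

Step 25
Reactants: 43 ring-half trienyne (C1'–C14'); 26 acyclic heptaenyl bromide (C1–C15')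
Product: 45 bis-silylated C50 carotenoid, via alkenylalane 44 (not isolated)
Conditions: 43, Me3Al (2 equiv), Cp2ZrCl2 (0.25 equiv), (CH2Cl)2, 23 °C; volatiles removed in vacuo; then 26 (1.0 equiv), ZnCl2 (1 equiv), Pd2(dba)3 (2.5 mol %), P(2-furyl)3 (10 mol %), DMF, 23 °C, dark, argon
Reagents that add atoms: trimethylaluminium, C[Al](C)C
Why: Cp2ZrCl2 and Me3Al form a polarised Zr–CH3 species that adds syn across the terminal C13'≡C14' alkyne with methyl going to the internal carbon C13', and Zr-to-Al exchange gives alkenylalane 44; ZnCl2 then relays the alkenyl group to palladium, which has inserted as zerovalent palladium into the C15'–Br bond of 26 with retention, and reductive elimination forms the C14'–C15' bond. The closest known reaction type is the tandem of zirconium-catalysed carboalumination and Negishi cross-coupling used to assemble oligoene and carotenoid chains. No ring is closed and no stereocentre is created; the new stereo-element is the E geometry of C13'=C14', controlled by the syn addition, while C15=C15' keeps the E geometry of 26 because oxidative addition, transmetalation and reductive elimination are all stereoretentive. The step needs chemoselectivity for the single alkyne over the five C=C bonds of 43 and regioselectivity for methyl at C13'; both are secured by the much higher carbometalation rate of a terminal alkyne and by aluminium preferring the unhindered terminal carbon. Removal of excess Me3Al before the coupling suppresses methyl transfer, and the two silyl ethers keep both hydroxyl groups from protonating 44.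

Step 26
Reactants: 45 bis-silylated C50 carotenoid
Product: 46 target CNP0409952.1
Conditions: TBAF (4 equiv), THF, 0 to 23 °C, dark, argon
Reagents that add atoms: none
Why: Fluoride-induced cleavage of both silyl ethers is driven by Si–F bond formation under nearly neutral conditions that leave the polyene geometry and the three stereocentres untouched.

Compound list
1 | acetylene | C#C | starting material
2 | (E)-1-bromo-2-iodoethene | Br/C=C/I | intermediate
3 | ethynyltrimethylsilane | C#C[Si](C)(C)C | starting material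
4 | (E)-(4-bromobut-3-en-1-ynyl)trimethylsilane | Br/C=C/C#C[Si](C)(C)C | intermediate
5 | prop-2-yn-1-ol | C#CCO | starting material
6 | (E)-alkenylalane of propargyl alcohol, O- and C-bound AlMe2, methyl cis to aluminium | C[Al](C)/C=C(\C)CO[Al](C)C | intermediate
7 | (2E,4E)-2-methyl-7-(trimethylsilyl)hepta-2,4-dien-6-yn-1-ol | OC/C(C)=C/C=C/C#C[Si](C)(C)C | intermediate
8 | [(3E,5E)-7-bromo-6-methylhepta-3,5-dien-1-ynyl]trimethylsilane | BrC/C(C)=C/C=C/C#C[Si](C)(C)C | intermediate
9 | (R)-4-benzyloxazolidin-2-one | O=C1N[C@H](Cc2ccccc2)CO1 | starting material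
10 | 3-methylbut-2-enoyl chloride | CC(C)=CC(=O)Cl | starting material
11 | (R)-4-benzyl-3-(3-methylbut-2-enoyl)oxazolidin-2-one | CC(C)=CC(=O)N1[C@H](Cc2ccccc2)COC1=O | intermediate
12 | 1-bromo-3-methylbut-2-ene (prenyl bromide) | CC(C)=CCBr | starting material
13 | (R)-4-benzyl-3-[(R)-5-methyl-2-(prop-1-en-2-yl)hex-4-enoyl]oxazolidin-2-one | CC(C)=CC[C@@H](C(=O)N1[C@H](Cc2ccccc2)COC1=O)C(C)=C | intermediate
14 | (R)-lavandulol, (R)-5-methyl-2-(prop-1-en-2-yl)hex-4-en-1-ol | CC(C)=CC[C@@H](CO)C(C)=C | intermediate
15 | (R)-3-(iodomethyl)-2,6-dimethylhepta-1,5-diene | CC(C)=CC[C@@H](CI)C(C)=C | intermediate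
16 | sodium benzenesulfinate | [Na+].[O-]S(=O)c1ccccc1 | starting material
17 | (R)-lavandulyl phenyl sulfone | CC(C)=CC[C@@H](CS(=O)(=O)c1ccccc1)C(C)=C | intermediate
18 | (R)-2,6-dimethyl-3-[(phenylsulfonyl)methyl]hept-5-en-2-ol | CC(C)=CC[C@@H](CS(=O)(=O)c1ccccc1)C(C)(C)O | intermediate
19 | triethylsilyl ether of 18 (R) | CC(C)=CC[C@@H](CS(=O)(=O)c1ccccc1)C(C)(C)O[Si](CC)(CC)CC | intermediate
20 | C3-alkylated sulfone, C2 fixed (R), C3 epimer mixture, (5E,7E)-dienyne chain with C10 silyl group | CC(C)=CC[C@@H](C(C/C(C)=C/C=C/C#C[Si](C)(C)C)S(=O)(=O)c1ccccc1)C(C)(C)O[Si](CC)(CC)CC | intermediate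
21 | triethyl{[(3S,4E,6E,8E)-2,6-dimethyl-3-(3-methylbut-2-enyl)undeca-4,6,8-trien-10-yn-2-yl]oxy}silane | CC(C)=CC[C@@H](/C=C/C(C)=C/C=C/C#C)C(C)(C)O[Si](CC)(CC)CC | intermediate
22 | all-E tetraenyl dimethylalane from 21 (Al on C10, new methyl on C9) | CC(C)=CC[C@@H](/C=C/C(C)=C/C=C/C(C)=C/[Al](C)C)C(C)(C)O[Si](CC)(CC)CC | intermediate
23 | all-E pentaenyne with trimethylsilyl group on C14, (2S) | CC(C)=CC[C@@H](/C=C/C(C)=C/C=C/C(C)=C/C=C/C#C[Si](C)(C)C)C(C)(C)O[Si](CC)(CC)CC | intermediate
24 | all-E terminal pentaenyne C1–C14, (2S), C1 triethylsilyl ether | CC(C)=CC[C@@H](/C=C/C(C)=C/C=C/C(C)=C/C=C/C#C)C(C)(C)O[Si](CC)(CC)CC | intermediate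
25 | all-E hexaenyl dimethylalane from 24 (Al on C14, new methyl on C13) | CC(C)=CC[C@@H](/C=C/C(C)=C/C=C/C(C)=C/C=C/C(C)=C/[Al](C)C)C(C)(C)O[Si](CC)(CC)CC | intermediate
26 | all-E heptaenyl bromide C1–C15' (Br on C15'), (2S), C1 triethylsilyl ether | CC(C)=CC[C@@H](/C=C/C(C)=C/C=C/C(C)=C/C=C/C(C)=C/C=C/Br)C(C)(C)O[Si](CC)(CC)CC | intermediate
27 | 2-methyl-2-vinyloxirane (racemic) | CC1(C=C)CO1 | starting material
28 | (E)-4-chloro-2-methylbut-2-en-1-ol | OC/C(C)=C/CCl | intermediate
29 | tert-butyl{[(E)-4-chloro-2-methylbut-2-enyl]oxy}dimethylsilane | CC(C)(C)[Si](C)(C)OC/C(C)=C/CCl | intermediate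
30 | tert-butyl{[(E)-4-iodo-2-methylbut-2-enyl]oxy}dimethylsilane | CC(C)(C)[Si](C)(C)OC/C(C)=C/CI | intermediate
31 | (R)-4-benzyl-3-[(2R,4E)-6-(tert-butyldimethylsilyloxy)-5-methyl-2-(prop-1-en-2-yl)hex-4-enoyl]oxazolidin-2-one | CC(C)(C)[Si](C)(C)OC/C(C)=C/C[C@@H](C(=O)N1[C@H](Cc2ccccc2)COC1=O)C(C)=C | intermediate
32 | (2R,4E)-6-[(tert-butyldimethylsilyl)oxy]-5-methyl-2-(prop-1-en-2-yl)hex-4-en-1-ol | CC(C)(C)[Si](C)(C)OC/C(C)=C/C[C@@H](CO)C(C)=C | intermediate
33 | primary iodide derived from 32 (R,E) | CC(C)(C)[Si](C)(C)OC/C(C)=C/C[C@@H](CI)C(C)=C | intermediate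
34 | 4-methyl-2,5-dihydro-1,2-oxamagnesole (cyclic alkenylmagnesium alkoxide) | CC1=C[Mg]OC1 | intermediate
35 | (Z)-3-iodo-2-methylprop-2-en-1-ol | OC/C(C)=C\I | intermediate
36 | diethyl [(phenylsulfonyl)methyl]phosphonate | CCOP(=O)(CS(=O)(=O)c1ccccc1)OCC | starting material
37 | (Z)-3-iodo-2-methylprop-2-enal | O=C/C(C)=C\I | intermediate
38 | {[(1E,3Z)-4-iodo-3-methylbuta-1,3-dienyl]sulfonyl}benzene | I/C=C(C)\C=C\S(=O)(=O)c1ccccc1 | intermediate
39 | alkylzinc iodide derived from 33 | CC(C)(C)[Si](C)(C)OC/C(C)=C/C[C@@H](C[Zn]I)C(C)=C | intermediate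
40 | (1E,3Z,6R,8E)-10-(tert-butyldimethylsilyloxy)-3,9-dimethyl-1-(phenylsulfonyl)-6-(prop-1-en-2-yl)deca-1,3,8-triene | CC(C)(C)[Si](C)(C)OC/C(C)=C/C[C@@H](C/C=C(C)\C=C\S(=O)(=O)c1ccccc1)C(C)=C | intermediate
41 | {[(1R,5R)-5-[(E)-4-(tert-butyldimethylsilyloxy)-3-methylbut-2-enyl]-2,6,6-trimethylcyclohex-2-enyl]methylsulfonyl}benzene (substituents cis) | O=S(=O)(c1ccccc1)C[C@@H]1C(C)=CC[C@H](C/C=C(\C)CO[Si](C)(C)C(C)(C)C)C1(C)C | intermediate
42 | C7'-alkylated sulfone, ring centres as in 41, C7' epimer mixture | O=S(=O)(c1ccccc1)C(C/C(C)=C/C=C/C#C[Si](C)(C)C)[C@@H]1C(C)=CC[C@H](C/C=C(\C)CO[Si](C)(C)C(C)(C)C)C1(C)C | intermediate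
43 | all-E terminal trienyne C1'–C14', (2'R,6'R), C4'' tert-butyldimethylsilyl ether | C#C/C=C/C=C(C)/C=C/[C@@H]1C(C)=CC[C@H](C/C=C(\C)CO[Si](C)(C)C(C)(C)C)C1(C)C | intermediate
44 | all-E tetraenyl dimethylalane from 43 (Al on C14', new methyl C20' on C13') | C[Al](C)/C=C(C)/C=C/C=C(C)/C=C/[C@@H]1C(C)=CC[C@H](C/C=C(\C)CO[Si](C)(C)C(C)(C)C)C1(C)C | intermediate
45 | all-E (2S,2'R,6'R) C50 carotenoid, C1 triethylsilyl ether and C4'' tert-butyldimethylsilyl ether | CC(C)=CC[C@@H](/C=C/C(C)=C/C=C/C(C)=C/C=C/C(C)=C/C=C/C=C(C)/C=C/C=C(C)/C=C/[C@@H]1C(C)=CC[C@H](C/C=C(\C)CO[Si](C)(C)C(C)(C)C)C1(C)C)C(C)(C)O[Si](CC)(CC)CC | intermediate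
46 | (all-E,2S,2'R,6'R)-2'-[(E)-4-hydroxy-3-methylbut-2-enyl]-2-(3-methylbut-2-enyl)-3,4-didehydro-1,2-dihydro-psi,epsilon-caroten-1-ol | CC(C)=CC[C@@H](/C=C/C(C)=C/C=C/C(C)=C/C=C/C(C)=C/C=C/C=C(C)/C=C/C=C(C)/C=C/[C@@H]1C(C)=CC[C@H](C/C=C(\C)CO)C1(C)C)C(C)(C)O | target

Total step count: 26. Longest linear sequence: 12 steps (steps 5 to 14, then 25 and 26).

Steps most likely to fail

Step 23.
- What may go wrong: hydrogen atom transfer may go to the dienyl sulfone instead of the isopropenyl group, so the acceptor is lost by reduction. Facial selectivity at C6' may also be poor.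
- Idea of the fallback: make the same C1' radical by photoredox decarboxylation of a tert-alkyl oxalate, so that no metal hydride ever meets the acceptor.
- Route: it sets out from 32. Mukaiyama hydration as in step 10 would give the diol F1. Appel-type iodination of its primary hydroxyl group would give the iodo alcohol F2. Acylation with methyl chlorooxoacetate (Et3N, DMAP, CH2Cl2) would give the tert-alkyl methyl oxalate F3. Zinc insertion and Negishi coupling with 38, as in step 22, would give the oxalate-bearing dienyl sulfone F4. CsOH in aqueous THF would give the caesium oxalate F5. Irradiation with blue light in the presence of Ir[dF(CF3)ppy]2(dtbbpy)PF6 in aqueous DME would expel CO2 and close the ring by the same six-exo Giese addition. This comes back to the route at 41.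

Step 25.
- What may go wrong: the heptaenyl bromide may decompose or lose its double-bond geometry while transmetalation is slow. Methyl transfer or homocoupling may compete with the transfer of the large alkenyl group.
- Idea of the fallback: form the same bond by a Stille coupling of two isolated and purified partners.
- Route: it sets out from 43 and 24. Carboalumination of 43 as before, quenched with I2, would give the tetraenyl iodide F6. The same sequence on 24 would give the hexaenyl iodide F7. Stille coupling of F7 with excess (E)-1,2-bis(tributylstannyl)ethene (Pd2(dba)3, AsPh3, NMP, 23 °C) would give the heptaenylstannane F8. Stille coupling of F6 with F8 under the same catalyst comes back to the route at 45.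

Step 24.
- What may go wrong: the base-induced elimination may run toward C6', may drag the ring double bond into conjugation by deprotonation of the doubly allylic C6'–H, or may give incomplete E selectivity at C7'=C8'.
- Idea of the fallback: replace the basic elimination by a reductive one (Julia–Lythgoe olefination).
- Route: it sets out from 41 and 7. MnO2 oxidation of 7 would give the dienynal F9. Addition of lithiated 41 to F9 and trapping with benzoyl chloride would give the beta-benzoyloxy sulfone F10. SmI2 with DMPU in THF at −78 °C would give the silylated trienyne F11. K2CO3 in MeOH comes back to the route at 43.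

Further compounds
F1 | step 23 | (3S,5E)-7-(tert-butyldimethylsilyloxy)-3-(hydroxymethyl)-2,6-dimethylhept-5-en-2-ol | CC(C)(C)[Si](C)(C)OC/C(C)=C/C[C@@H](CO)C(C)(C)O
F2 | step 23 | (3R,5E)-7-(tert-butyldimethylsilyloxy)-3-(iodomethyl)-2,6-dimethylhept-5-en-2-ol | CC(C)(C)[Si](C)(C)OC/C(C)=C/C[C@@H](CI)C(C)(C)O
F3 | step 23 | methyl oxalate of the tertiary alcohol F2 | CC(C)(C)[Si](C)(C)OC/C(C)=C/C[C@@H](CI)C(C)(C)OC(=O)C(=O)OC
F4 | step 23 | (1E,3Z)-dienyl phenyl sulfone bearing the tert-alkyl methyl oxalate at C1' | CC(C)(C)[Si](C)(C)OC/C(C)=C/C[C@@H](C/C=C(C)\C=C\S(=O)(=O)c1ccccc1)C(C)(C)OC(=O)C(=O)OC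
F5 | step 23 | caesium oxalate derived from F4 | CC(C)(C)[Si](C)(C)OC/C(C)=C/C[C@@H](C/C=C(C)\C=C\S(=O)(=O)c1ccccc1)C(C)(C)OC(=O)C(=O)[O-].[Cs+]
F6 | step 25 | all-E tetraenyl iodide of the ring half (I on C14', methyl on C13') | I/C=C(C)/C=C/C=C(C)/C=C/[C@@H]1C(C)=CC[C@H](C/C=C(\C)CO[Si](C)(C)C(C)(C)C)C1(C)C
F7 | step 25 | all-E hexaenyl iodide of the acyclic half (I on C14) | CC(C)=CC[C@@H](/C=C/C(C)=C/C=C/C(C)=C/C=C/C(C)=C/I)C(C)(C)O[Si](CC)(CC)CC
F8 | step 25 | all-E heptaenyl tributylstannane of the acyclic half (Sn on C15') | CC(C)=CC[C@@H](/C=C/C(C)=C/C=C/C(C)=C/C=C/C(C)=C/C=C/[Sn](CCCC)(CCCC)CCCC)C(C)(C)O[Si](CC)(CC)CC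
F9 | step 24 | (2E,4E)-2-methyl-7-(trimethylsilyl)hepta-2,4-dien-6-ynal | O=C/C(C)=C/C=C/C#C[Si](C)(C)C
F10 | step 24 | beta-benzoyloxy sulfone from 41 and F9 (C7' and C8' epimer mixture) | O=S(=O)(c1ccccc1)C(C(OC(=O)c1ccccc1)/C(C)=C/C=C/C#C[Si](C)(C)C)[C@@H]1C(C)=CC[C@H](C/C=C(\C)CO[Si](C)(C)C(C)(C)C)C1(C)C
F11 | step 24 | all-E trienyne of the ring half with trimethylsilyl group on C14' | C[Si](C)(C)C#C/C=C/C=C(C)/C=C/[C@@H]1C(C)=CC[C@H](C/C=C(\C)CO[Si](C)(C)C(C)(C)C)C1(C)C
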